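## Analysis of the target

1. The target 14 is a (3R)-3-alkyl-5,7-dimethoxyphthalide (lactone C1/O2/C3, arene C3a–C7a). C3 carries an unbranched hexamethylene linker (C1″–C6″) that ends at C2′ of a 7′-methyl-1,6-dioxaspiro[4.4]nonane (ring A: O1′–C2′–C3′–C4′–C5′; ring B: C5′–O6′–C7′–C8′–C9′).
2. There are four stereocentres: C3 (R), C2′ (S), C5′ (R) and C7′ (S). C3 and C2′ are separated by six methylene groups, so the phthalide centre cannot be relayed from the ketal and needs its own source of chirality.
3. C2′ and C7′ have the same (S) configuration and each is 1,4-related to the ketal carbon. C4′–C5′–C9′ is therefore an acetone unit flanked on both sides by a CH2–CH(O) unit (C3′–C2′ and C8′–C7′); this local two-fold pattern is the feature the route is built on.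
4. The spiro carbon C5′ is the awkward centre. In 14 the linker and the methyl group both lie anti to the oxygen of the other ring, in the C5′ epimer both lie syn, and two five-membered rings give almost no anomeric or steric preference between the two.
5. C5′ also epimerises by ring opening under mild acid, so it cannot be fixed by a bond-forming step and then kept; it can only be taken out of an equilibrium.
6. The sensitive groups are the ketal (acid), the lactone with its benzylic, oxygen-bearing C3–H (strong bases, nucleophiles, hydrogenolysis of C3–O2) and the electron-rich arene (electrophiles, oxidants).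
7. The difficulty is economy rather than any single ring: two unrelated stereochemical domains, a dissonant 1,4-dioxygen pattern and an uncontrollable spiro centre lead to long, protecting-group-heavy fragment syntheses unless the ketal half is assembled in one operation.

## Retrosynthetic reasoning

**14 ⇒ 13.** No bond is cut. 14 is traced back to the pair of C5′ epimers 13, from which it is separated while the other epimer is returned to the equilibrium. Since C5′ epimerises with any trace of acid, control at an earlier stage would be lost again; leaving it to the last operation lets every earlier step ignore this centre.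

**13 ⇒ 12.** The lactone is cut at C1–C7a and C1–O2, which removes the carbonyl carbon and leaves an aryl bromide at C7a and a free benzylic alcohol at C3. The lactone is the group least compatible with organometallic C–C bond formation at C3, whereas a C–Br bond is inert there. The forward step must insert one carbon between C7a and the C3 oxygen without touching the C3–O bond, so the stereocentre is not at risk.

**12 ⇒ 8 + 9.** The C3–C1″ bond is cut. This is the bond at the stereocentre, so fragment union and asymmetric induction happen in the same step, and an aromatic aldehyde is the best substrate class for catalyst-controlled alkyl addition. Aldehyde 9 is commercial with the bromine already in place. The nucleophile needs only a terminal alkene (C1″=C2″ in 8) as its precursor, which is the one handle the key step must carry.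

**8 ⇒ 2 + 3 + 4 (key disconnection).** Four bonds are cut at once: C3′–C4′, C8′–C9′ and both ketal C–O bonds. The acetone unit C4′–C5′–C9′ is 3, ring A's arm is epoxide 2 and ring B's arm is epoxide 4. Each epoxide brings its carbinol carbon in the correct configuration, and an enolate-type carbon opening an epoxide gives exactly the 1,4-relationship required. No redox adjustment and no protecting group is needed; the forward reaction must alkylate the two α-carbons of 3 in turn with two different epoxides and then close both rings.

**2 ⇒ 1.** The (S)-epoxide is taken from the commercial racemate 1 by hydrolytic kinetic resolution.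

## Alternatives that were turned down

**Alternative 1:** The textbook route cuts the linker in its middle (C3″–C4″) as a C=C bond. A Julia–Kocienski olefination of spiroketal sulfone A1 with phthalide aldehyde A2 would give alkene A3, which is then hydrogenated. It was turned down for these reasons:
- Both halves need their own multi-step syntheses: A1 from a protected dihydroxy ketone, A2 by an asymmetric addition, chain extension and lactonisation.
- The metalated sulfone meets a lactone whose C3–H is acidic, so epimerisation and lactone attack are likely.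
- The C=C bond is made only to be erased, next to a benzylic C3–O2 bond that is open to hydrogenolysis.
- Nothing is gained for C5′, at roughly three times the step count.

**Alternative 2:** Both ketal C–O bonds are formed last by gold-catalysed double hydroalkoxylation (5-exo-dig, then 5-endo closure onto the same carbon) of alkynediol A4, which already carries the phthalide. The attraction is that C5′ appears only in the final step. It was turned down for these reasons:
- A4 can only be reached by an acetylide/epoxide union that neither the lactone nor the acidic C3–H tolerates.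
- The phthalide would therefore have to be completed afterwards, in the presence of an internal alkyne and two hydroxyls that then need protection.
- The alkyne half is not commercial in enantiopure form.
- A 6-endo closure can compete.
- The route is three to four steps longer and gives no better control of C5′.

The reaction type is kept as the fallback for step 2 on a substrate without the phthalide.

**Alternative 3:** Both ketal C–O bonds are formed by two successive alkoxy-radical 1,5-hydrogen transfers at the future C5′ (hypoiodite conditions, visible light) from saturated diol A5. The attraction is a precursor with no carbonyl at all. It was turned down for these reasons: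
- The oxygen radical on the future C2′ has two equivalent δ-methylene groups (the future C5′ and C4″), so the first hydrogen transfer is unselective.
- The hypoiodite reagent iodinates electron-rich dimethoxyarenes and can attack the benzylic C3–H.
- A5 has no symmetry-based shortcut.
- The spiro centre would still be formed unselectively.

Key step: step 2

## Route

Assumption: C5′ cannot be fixed kinetically, so compounds 8 and 10–13 are carried as the pair of C5′ epimers (their SMILES leave this atom undefined) and the single isomer is obtained in step 5.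

Step 1
Reactants: 1 rac-2-(hex-5-en-1-yl)oxirane (1,2-epoxy-7-octene)
Product: 2 (S)-2-(hex-5-en-1-yl)oxirane
Conditions: (S,S)-(salen)Co(III)OAc (0.5 mol %), H2O (0.55 equiv), neat, 0 °C → rt; distillation
Reagents that add atoms: none
Why: Hydrolytic kinetic resolution; the (S,S)-catalyst should hydrate the (R)-epoxide selectively and leave 2, whose stereocentre becomes C2′ (if the sense were opposite, the antipodal catalyst is equally available).

Step 2
Reactants: 3 acetone N,N-dimethylhydrazone; 4 (S)-propylene oxide; 2 (S)-2-(hex-5-en-1-yl)oxirane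
Product: 8 (2S,7S)-2-(hex-5-en-1-yl)-7-methyl-1,6-dioxaspiro[4.4]nonane (C5 epimer pair), via (2S)-5-(2,2-dimethylhydrazinylidene)hexan-2-ol 5 (not isolated), via (2S,8S)-5-(2,2-dimethylhydrazinylidene)tetradec-13-ene-2,8-diol 6 (not isolated), via (2S,8S)-2,8-dihydroxytetradec-13-en-5-one 7 (not isolated)
Conditions: 3, n-BuLi (1.05 equiv), THF, −78 → 0 °C; 4, 0 °C → rt; n-BuLi (1.05 equiv), −78 → 0 °C; 2 (limiting), 0 °C → rt; then 2 M aq. HCl/Et2O, rt
Reagents that add atoms: none
Why: Deprotonated 3 (a lithium azaenolate) opens 4 by SN2 attack at the unsubstituted carbon, forming C8′–C9′ and giving 5 as its lithium alkoxide; a second metalation at the remaining α′-methyl gives an azaenolate that opens 2 in the same way, forming C3′–C4′ and giving 6. Aqueous acid hydrolyses the hydrazone to 7, whose two γ-hydroxyls add in turn to the carbonyl carbon (hemiketal, then capture of the oxocarbenium ion), each closure being 5-exo-trig, to give both rings of 8. The closest known reaction type is the one-pot α,α′-dialkylation of acetone dimethylhydrazone with two oxiranes followed by acid-induced spiroketalisation, established for simple 1,6-dioxaspiro[4.4]nonanes. C2′ and C7′ are not created here: they are the epoxide carbinol carbons, untouched because attack is at CH2, so both keep the S configuration. C5′ forms under equilibrating conditions and is not controlled, so both epimers are expected in similar amounts. The selectivities needed are α′ over α in the second metalation (kinetic preference of dimethylhydrazones for the less substituted carbon), terminal over internal epoxide carbon (steric), and inertness of the terminal alkene to azaenolates and dilute acid. Using 2 as the second, limiting electrophile keeps the volatile 4 in the position where excess is cheap.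

Step 3
Reactants: 8 (2S,7S)-2-(hex-5-en-1-yl)-7-methyl-1,6-dioxaspiro[4.4]nonane; 9 2-bromo-3,5-dimethoxybenzaldehyde
Product: 12 (1R)-1-(2-bromo-3,5-dimethoxyphenyl)-7-[(2S,7S)-7-methyl-1,6-dioxaspiro[4.4]nonan-2-yl]heptan-1-ol (C5′ epimer pair), via diethyl{6-[(2S,7S)-7-methyl-1,6-dioxaspiro[4.4]nonan-2-yl]hexyl}borane 10 (not isolated), via bis{6-[(2S,7S)-7-methyl-1,6-dioxaspiro[4.4]nonan-2-yl]hexyl}zinc 11 (not isolated)
Conditions: 8, Et2BH (from BH3·SMe2 + 2 Et3B), 0 °C → rt; Et2Zn, 0 °C, then volatiles off in vacuo; Ti(OiPr)4, (1S,2S)-1,2-bis(trifluoromethanesulfonamido)cyclohexane (8 mol %), toluene, −20 °C, then 9 (limiting); aq. NH4Cl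
Reagents that add atoms: none
Why: Anti-Markovnikov hydroboration, boron–zinc exchange and titanium/bis(sulfonamide)-catalysed asymmetric addition of the functionalised dialkylzinc to an aromatic aldehyde form C3–C1″. The chiral titanium complex alone sets the new centre: the (1S,2S)-ligand should direct the alkyl group to the Re face and give the (R)-carbinol (the antipodal ligand would be used if the sense were opposite), since the ketal centres are too remote to interfere. An excess of 11 is accepted because 8 is two steps from commodity materials.

Step 4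
Reactants: 12 (1R)-1-(2-bromo-3,5-dimethoxyphenyl)-7-[(2S,7S)-7-methyl-1,6-dioxaspiro[4.4]nonan-2-yl]heptan-1-ol
Product: 13 (3R)-5,7-dimethoxy-3-{6-[(2S,7S)-7-methyl-1,6-dioxaspiro[4.4]nonan-2-yl]hexyl}-2-benzofuran-1(3H)-one (C5′ epimer pair)
Conditions: Pd(OAc)2 (5 mol %), Xantphos (6 mol %), CO (1 atm), Et3N, toluene, 90 °C
Reagents that add atoms: carbon monoxide, [C-]#[O+]
Why: Palladium-catalysed carbonylative lactonisation of a 2-bromobenzylic alcohol (oxidative addition, CO insertion, intramolecular capture of the acyl-palladium by the hydroxyl) closes the five-membered lactone. The C3–O bond is never broken, so C3 stays R, and the basic medium leaves the ketal untouched.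

Step 5
Reactants: 13 (3R)-5,7-dimethoxy-3-{6-[(2S,7S)-7-methyl-1,6-dioxaspiro[4.4]nonan-2-yl]hexyl}-2-benzofuran-1(3H)-one (C5′ epimer pair)
Product: 14 (3R)-5,7-dimethoxy-3-{6-[(2S,5R,7S)-7-methyl-1,6-dioxaspiro[4.4]nonan-2-yl]hexyl}-2-benzofuran-1(3H)-one
Conditions: preparative HPLC (SiO2, hexane/EtOAc); remaining C5′-epimer fraction: PPTS (5 mol %), CH2Cl2, rt, then HPLC again (repeated)
Reagents that add atoms: none
Why: The two components of 13 are diastereomers and should be separable; mild acid reopens the ketal through the ring-opened oxocarbenium ion and restores the equilibrium pair (thermodynamic spiroketal equilibration), so repeated separation and equilibration should funnel 13 into 14. C3, C2′ and C7′ cannot ionise under these conditions and are unaffected.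

## Compound list

1 | rac-2-(hex-5-en-1-yl)oxirane | C=CCCCCC1CO1 | starting material
2 | (S)-2-(hex-5-en-1-yl)oxirane | C=CCCCC[C@H]1CO1 | intermediate
3 | acetone N,N-dimethylhydrazone | CC(C)=NN(C)C | starting material
4 | (S)-propylene oxide | C[C@H]1CO1 | starting material
5 | (2S)-5-(2,2-dimethylhydrazinylidene)hexan-2-ol (formed as lithium alkoxide) | C[C@H](O)CCC(C)=NN(C)C | intermediate (not isolated)
6 | (2S,8S)-5-(2,2-dimethylhydrazinylidene)tetradec-13-ene-2,8-diol | C[C@H](O)CCC(=NN(C)C)CC[C@@H](O)CCCCC=C | intermediate (not isolated)
7 | (2S,8S)-2,8-dihydroxytetradec-13-en-5-one | C[C@H](O)CCC(=O)CC[C@@H](O)CCCCC=C | intermediate (not isolated)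
8 | (2S,7S)-2-(hex-5-en-1-yl)-7-methyl-1,6-dioxaspiro[4.4]nonane, C5 epimer pair | C=CCCCC[C@H]1CCC2(CC[C@H](C)O2)O1 | intermediate
9 | 2-bromo-3,5-dimethoxybenzaldehyde | O=Cc1cc(OC)cc(OC)c1Br | starting material
10 | diethyl{6-[(2S,7S)-7-methyl-1,6-dioxaspiro[4.4]nonan-2-yl]hexyl}borane, C5′ epimer pair | CCB(CC)CCCCCC[C@H]1CCC2(CC[C@H](C)O2)O1 | intermediate (not isolated)
11 | bis{6-[(2S,7S)-7-methyl-1,6-dioxaspiro[4.4]nonan-2-yl]hexyl}zinc, C5′ epimers | C[C@H]1CCC2(CC[C@H](CCCCCC[Zn]CCCCCC[C@H]3CCC4(CC[C@H](C)O4)O3)O2)O1 | intermediate (not isolated)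
12 | (1R)-1-(2-bromo-3,5-dimethoxyphenyl)-7-[(2S,7S)-7-methyl-1,6-dioxaspiro[4.4]nonan-2-yl]heptan-1-ol, C5′ epimer pair | COc1cc(OC)c(Br)c(c1)[C@H](O)CCCCCC[C@H]1CCC2(CC[C@H](C)O2)O1 | intermediate
13 | (3R)-5,7-dimethoxy-3-{6-[(2S,7S)-7-methyl-1,6-dioxaspiro[4.4]nonan-2-yl]hexyl}-2-benzofuran-1(3H)-one, C5′ epimer pair | COc1cc(OC)c2c(c1)[C@@H](CCCCCC[C@H]1CCC3(CC[C@H](C)O3)O1)OC2=O | intermediate
14 | (3R)-5,7-dimethoxy-3-{6-[(2S,5R,7S)-7-methyl-1,6-dioxaspiro[4.4]nonan-2-yl]hexyl}-2-benzofuran-1(3H)-one | COc1cc(OC)c2c(c1)[C@@H](CCCCCC[C@H]1CC[C@@]3(CC[C@H](C)O3)O1)OC2=O | target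

## Step count and risks

Total steps: 5. Longest linear sequence: 5 (1 → 2 → 8 → 12 → 13 → 14); 3, 4 and 9 enter as commercial materials.

**Step 2 (key step).** The second metalation and alkylation take place on a lithium alkoxide aggregate. The likely failures are incomplete or slow opening of 2, competing deprotonation at the already substituted α-carbon leading to regioisomeric dialkylation, and loss of the volatile 4 before it reacts. The fallback replaces the acetone linchpin by an alkyne as the latent ketone and sets out from 2 and 4. Lithiated 1-(trimethylsilyl)propyne opens 2 to give (5S)-1-(trimethylsilyl)undec-10-en-1-yn-5-ol F1, and K2CO3/MeOH removes the silyl group to give (5S)-undec-10-en-1-yn-5-ol F2. Its alkoxide–acetylide (2 equiv n-BuLi) opens 4 in the presence of BF3·OEt2 to give (2S,8S)-tetradec-13-en-4-yne-2,8-diol F3. Catalytic AuCl in CH2Cl2, followed by a trace of PPTS, effects double hydroalkoxylation at the alkyne carbon that becomes C5′ and returns to the route at 8.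

**Step 3.** The likely failures are incomplete boron–zinc exchange and slow or poorly face-selective alkyl transfer if the ketal oxygens bind titanium or zinc, together with waste of 8 through the non-transferred alkyl group. The fallback moves stereocontrol from C–C bond formation to a ketone reduction and sets out from 11 and 9. Ligand-free Ti(OiPr)4-promoted addition gives the C1-epimeric carbinol (1RS)-1-(2-bromo-3,5-dimethoxyphenyl)-7-[(2S,7S)-7-methyl-1,6-dioxaspiro[4.4]nonan-2-yl]heptan-1-ol F4. Dess–Martin oxidation (NaHCO3 buffer) gives the aryl ketone 1-(2-bromo-3,5-dimethoxyphenyl)-7-[(2S,7S)-7-methyl-1,6-dioxaspiro[4.4]nonan-2-yl]heptan-1-one F5. Reduction with (S)-Me-CBS/BH3·SMe2, with the aryl group as the large substituent, should give the (R)-alcohol and returns to the route at 12.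

**Step 4.** Oxidative addition into the electron-rich, doubly ortho-substituted C–Br bond may be slow, and a palladium alkoxide may undergo β-hydride elimination, which oxidises the carbinol and reduces the C–Br bond. The fallback replaces catalysis by an organolithium carboxylation and sets out from 12. n-BuLi (2.2 equiv, THF, −78 °C) forms the alkoxide and exchanges bromine for lithium; CO2 and mild acidic work-up give 2-{(1R)-1-hydroxy-7-[(2S,7S)-7-methyl-1,6-dioxaspiro[4.4]nonan-2-yl]heptyl}-4,6-dimethoxybenzoic acid F6. This should lactonise spontaneously or with a trace of PPTS and returns to the route at 13.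

**Step 5.** The two C5′ epimers may not be resolved on a preparative scale, or the equilibrium may lie against 14 so that many cycles are needed. The fallback moves the resolution to an earlier compound with a derivatisable hydroxyl and sets out from 12. 3,5-Dinitrobenzoyl chloride/pyridine gives the ester (1R)-1-(2-bromo-3,5-dimethoxyphenyl)-7-[(2S,7S)-7-methyl-1,6-dioxaspiro[4.4]nonan-2-yl]heptyl 3,5-dinitrobenzoate F7 as the epimer pair. Crystallisation or chromatography should isolate the (5′R) ester (1R)-1-(2-bromo-3,5-dimethoxyphenyl)-7-[(2S,5R,7S)-7-methyl-1,6-dioxaspiro[4.4]nonan-2-yl]heptyl 3,5-dinitrobenzoate F8, with the other ester recycled by acid equilibration. K2CO3/MeOH releases (1R)-1-(2-bromo-3,5-dimethoxyphenyl)-7-[(2S,5R,7S)-7-methyl-1,6-dioxaspiro[4.4]nonan-2-yl]heptan-1-ol F9. Under the acid-free conditions of step 4 this gives the single epimer directly and returns to the route at 14.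

## Further compounds

F1 | step 2 | (5S)-1-(trimethylsilyl)undec-10-en-1-yn-5-ol | C[Si](C)(C)C#CCC[C@@H](O)CCCCC=C
F2 | step 2 | (5S)-undec-10-en-1-yn-5-ol | C#CCC[C@@H](O)CCCCC=C
F3 | step 2 | (2S,8S)-tetradec-13-en-4-yne-2,8-diol | C[C@H](O)CC#CCC[C@@H](O)CCCCC=C
F4 | step 3 | (1RS)-1-(2-bromo-3,5-dimethoxyphenyl)-7-[(2S,7S)-7-methyl-1,6-dioxaspiro[4.4]nonan-2-yl]heptan-1-ol, C5′ epimers | COc1cc(OC)c(Br)c(c1)C(O)CCCCCC[C@H]1CCC2(CC[C@H](C)O2)O1
F5 | step 3 | 1-(2-bromo-3,5-dimethoxyphenyl)-7-[(2S,7S)-7-methyl-1,6-dioxaspiro[4.4]nonan-2-yl]heptan-1-one, C5′ epimers | COc1cc(OC)c(Br)c(c1)C(=O)CCCCCC[C@H]1CCC2(CC[C@H](C)O2)O1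
F6 | step 4 | 2-{(1R)-1-hydroxy-7-[(2S,7S)-7-methyl-1,6-dioxaspiro[4.4]nonan-2-yl]heptyl}-4,6-dimethoxybenzoic acid, C5′ epimers | COc1cc(OC)c(C(=O)O)c(c1)[C@H](O)CCCCCC[C@H]1CCC2(CC[C@H](C)O2)O1
F7 | step 5 | (1R)-1-(2-bromo-3,5-dimethoxyphenyl)-7-[(2S,7S)-7-methyl-1,6-dioxaspiro[4.4]nonan-2-yl]heptyl 3,5-dinitrobenzoate, C5′ epimer pair | COc1cc(OC)c(Br)c(c1)[C@H](OC(=O)c1cc(cc(c1)[N+](=O)[O-])[N+](=O)[O-])CCCCCC[C@H]1CCC2(CC[C@H](C)O2)O1
F8 | step 5 | (1R)-1-(2-bromo-3,5-dimethoxyphenyl)-7-[(2S,5R,7S)-7-methyl-1,6-dioxaspiro[4.4]nonan-2-yl]heptyl 3,5-dinitrobenzoate | COc1cc(OC)c(Br)c(c1)[C@H](OC(=O)c1cc(cc(c1)[N+](=O)[O-])[N+](=O)[O-])CCCCCC[C@H]1CC[C@@]2(CC[C@H](C)O2)O1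
F9 | step 5 | (1R)-1-(2-bromo-3,5-dimethoxyphenyl)-7-[(2S,5R,7S)-7-methyl-1,6-dioxaspiro[4.4]nonan-2-yl]heptan-1-ol | COc1cc(OC)c(Br)c(c1)[C@H](O)CCCCCC[C@H]1CC[C@@]2(CC[C@H](C)O2)O1
A1 | alternative 1 | 5-({3-[(7S)-7-methyl-1,6-dioxaspiro[4.4]nonan-2-yl]propyl}sulfonyl)-1-phenyl-1H-tetrazole, C2′ arranged as in the target, C5′ epimers | O=S(=O)(CCC[C@H]1CCC2(CC[C@H](C)O2)O1)c1nnnn1-c1ccccc1
A2 | alternative 1 | (3R)-5,7-dimethoxy-3-(3-oxopropyl)-2-benzofuran-1(3H)-one | O=CCC[C@H]1OC(=O)c2c(OC)cc(OC)cc12
A3 | alternative 1 | (3R)-5,7-dimethoxy-3-{6-[(2S,7S)-7-methyl-1,6-dioxaspiro[4.4]nonan-2-yl]hex-3-en-1-yl}-2-benzofuran-1(3H)-one, C5′ epimers | COc1cc(OC)c2c(c1)[C@@H](CCC=CCC[C@H]1CCC3(CC[C@H](C)O3)O1)OC2=O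
A4 | alternative 2 | (3R)-3-[(7S,13S)-7,13-dihydroxytetradec-9-yn-1-yl]-5,7-dimethoxy-2-benzofuran-1(3H)-one | COc1cc(OC)c2c(c1)[C@@H](CCCCCC[C@H](O)CC#CCC[C@H](C)O)OC2=O
A5 | alternative 3 | (3R)-3-[(7S,13S)-7,13-dihydroxytetradecyl]-5,7-dimethoxy-2-benzofuran-1(3H)-one | COc1cc(OC)c2c(c1)[C@@H](CCCCCC[C@H](O)CCCCC[C@H](C)O)OC2=O
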